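**Plan**

- Retrosynthesis: the eight C–Br bonds are cut first, then the four O–CH3 bonds, then the two bonds from pyrrole C2 and C5 to the ketone carbonyls, then the two bonds from pyrrole C3 and C4 to the aryl rings.
- Forward: no ring is built. A purchased N-silylpyrrole is dibrominated at C3/C4, arylated twice, desilylated, aroylated at C2/C5, demethylated, and brominated eight times in the last step.
- Enabling feature: each Br sits on a benzene carbon ortho to a phenolic OH whose para carbon is already bonded to pyrrole C3/C4 or to a ketone carbonyl. The pyrrole ring (N1–H, C2/C5 aroyl, C3/C4 aryl) has no C–H.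
- Stereochemistry: none. The target has no stereocentre and no stereogenic double bond.

Key step: step 6

Remark on the chemistry: in steps 1, 2 and 4 the half-converted compound is a single species and is numbered; in steps 5 and 6 and in the fallbacks the partly converted stages are mixtures of positional isomers of one reaction type and are not numbered, apart from the boron aryloxides that await hydrolysis.

**Route**

Step 1
Reactants: 1 1-(triisopropylsilyl)pyrrole
Product: 3 3,4-dibromo-1-(triisopropylsilyl)pyrrole, via 3-bromo-1-(triisopropylsilyl)pyrrole 2 (not isolated)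
Conditions: NBS (2.05 equiv), THF, −78 °C to rt
Reagents that add atoms: N-bromosuccinimide, O=C1CCC(=O)N1Br
Why: Electrophilic aromatic bromination in which the bulky triisopropylsilyl group on nitrogen screens C2 and C5, so both bromines should enter the β carbons C3 and C4.

Step 2
Reactants: 3 3,4-dibromo-1-(triisopropylsilyl)pyrrole; 4 4-methoxyphenylboronic acid
Product: 6 3,4-bis(4-methoxyphenyl)-1-(triisopropylsilyl)pyrrole, via 3-bromo-4-(4-methoxyphenyl)-1-(triisopropylsilyl)pyrrole 5 (not isolated)
Conditions: 4 (2.6 equiv), Pd(PPh3)4 (5 mol %), 2 M aq Na2CO3, toluene/EtOH, 85 °C, argon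
Reagents that add atoms: none
Why: Twofold Suzuki–Miyaura coupling in which zerovalent palladium inserts into each C–Br bond in turn and the carbonate-activated boronic acid transmetallates, a well-precedented way to 3,4-diarylpyrroles from N-silyl-3,4-dibromopyrroles; any silyl loss under the aqueous base is harmless because step 3 removes the group anyway.

Step 3
Reactants: 6 3,4-bis(4-methoxyphenyl)-1-(triisopropylsilyl)pyrrole
Product: 7 3,4-bis(4-methoxyphenyl)-1H-pyrrole
Conditions: Bu4NF (1.1 equiv), THF, 0 °C to rt; H2O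
Reagents that add atoms: none
Why: Fluoride-mediated N-desilylation driven by the strong Si–F bond, with protonation of the pyrrolide by water; nothing else in 6 is sensitive to fluoride.

Step 4
Reactants: 7 3,4-bis(4-methoxyphenyl)-1H-pyrrole; 8 4-methoxybenzoyl chloride
Product: 10 2,5-bis(4-methoxybenzoyl)-3,4-bis(4-methoxyphenyl)-1H-pyrrole, via 2-(4-methoxybenzoyl)-3,4-bis(4-methoxyphenyl)-1H-pyrrole 9 (not isolated)
Conditions: 8 (3 equiv) premixed with AlCl3 (5 equiv), CH2Cl2, 0 °C to reflux; ice/aq HCl
Reagents that add atoms: none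
Why: Friedel–Crafts acylation in which the acylium ion from 8 and AlCl3 attacks the free α carbons of the pyrrole, the most nucleophilic positions of 7; in monoketone 9 the only pyrrole C–H left is C5, which should still outpace the anisyl carbons ortho to AlCl3-complexed methoxy groups, so excess reagent and gentle heating should complete the second aroylation.

Step 5
Reactants: 10 2,5-bis(4-methoxybenzoyl)-3,4-bis(4-methoxyphenyl)-1H-pyrrole
Product: 12 2,5-bis(4-hydroxybenzoyl)-3,4-bis(4-hydroxyphenyl)-1H-pyrrole, via tetrakis(dibromoboryloxy) intermediate 11 (not isolated)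
Conditions: BBr3 (10 equiv), CH2Cl2, −78 °C to rt; then H2O, 0 °C
Reagents that add atoms: none
Why: Lewis acid cleavage of aryl methyl ethers, in which BBr3 binds each methoxy oxygen, bromide removes the methyl group by SN2 attack to leave the boron aryloxide 11, and water frees the four phenols; the diaryl ketones and the acyl-deactivated pyrrole should tolerate the reagent.

Step 6
Reactants: 12 2,5-bis(4-hydroxybenzoyl)-3,4-bis(4-hydroxyphenyl)-1H-pyrrole
Product: 13 2,5-bis(3,5-dibromo-4-hydroxybenzoyl)-3,4-bis(3,5-dibromo-4-hydroxyphenyl)-1H-pyrrole (CNP0269782.0)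
Conditions: Br2 (8.4 equiv), NaOAc (9 equiv), AcOH, 20 °C, dark; aq NaHSO3; crystallisation
Reagents that add atoms: bromine, BrBr
Why: Each of the eight substitutions is an electrophilic aromatic bromination in which a phenol ring attacks Br2 at a carbon ortho to its hydroxyl, giving an arenium ion that acetate deprotonates to restore the arene. The closest known reaction type is the ortho,ortho-dibromination of para-substituted phenols, such as 4-hydroxyphenyl ketones and 4-arylphenols, with Br2 in buffered acetic acid. No ring is closed and no stereocentre is created, so neither a mode of ring closure nor stereocontrol arises. The selectivity needed is complete bromination at the eight carbons ortho to the four hydroxyls and nowhere else; it is secured because the para carbon of every phenol is bonded to pyrrole C3 or C4 or to a ketone carbonyl, the carbons meta to OH are not activated, and the pyrrole has no C–H and is deactivated by its two aroyl groups. The two phenols para to a ketone are the slower pair, but hydroxyl activation should still carry them to the dibromo stage with the small excess of Br2, while NaOAc removes HBr and the measured charge of bromine limits ipso attack at the substituted para carbons. Any N–Br bond or dienone formed reversibly should be returned to product by the NaHSO3 quench.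

**Compound list**

1 | 1-(triisopropylsilyl)-1H-pyrrole | CC(C)[Si](C(C)C)(C(C)C)n1cccc1 | starting material
2 | 3-bromo-1-(triisopropylsilyl)-1H-pyrrole | CC(C)[Si](C(C)C)(C(C)C)n1ccc(Br)c1 | intermediate
3 | 3,4-dibromo-1-(triisopropylsilyl)-1H-pyrrole | CC(C)[Si](C(C)C)(C(C)C)n1cc(Br)c(Br)c1 | intermediate
4 | 4-methoxyphenylboronic acid | COc1ccc(B(O)O)cc1 | starting material
5 | 3-bromo-4-(4-methoxyphenyl)-1-(triisopropylsilyl)-1H-pyrrole | COc1ccc(cc1)-c1cn(cc1Br)[Si](C(C)C)(C(C)C)C(C)C | intermediate
6 | 3,4-bis(4-methoxyphenyl)-1-(triisopropylsilyl)-1H-pyrrole | COc1ccc(cc1)-c1cn(cc1-c1ccc(OC)cc1)[Si](C(C)C)(C(C)C)C(C)C | intermediate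
7 | 3,4-bis(4-methoxyphenyl)-1H-pyrrole | COc1ccc(cc1)-c1c[nH]cc1-c1ccc(OC)cc1 | intermediate
8 | 4-methoxybenzoyl chloride | COc1ccc(cc1)C(Cl)=O | starting material
9 | 2-(4-methoxybenzoyl)-3,4-bis(4-methoxyphenyl)-1H-pyrrole | COc1ccc(cc1)C(=O)c1[nH]cc(-c2ccc(OC)cc2)c1-c1ccc(OC)cc1 | intermediate
10 | 2,5-bis(4-methoxybenzoyl)-3,4-bis(4-methoxyphenyl)-1H-pyrrole | COc1ccc(cc1)C(=O)c1[nH]c(C(=O)c2ccc(OC)cc2)c(-c2ccc(OC)cc2)c1-c1ccc(OC)cc1 | intermediate
11 | 2,5-bis[4-(dibromoboryloxy)benzoyl]-3,4-bis[4-(dibromoboryloxy)phenyl]-1H-pyrrole | O=C(c1ccc(OB(Br)Br)cc1)c1[nH]c(C(=O)c2ccc(OB(Br)Br)cc2)c(-c2ccc(OB(Br)Br)cc2)c1-c1ccc(OB(Br)Br)cc1 | intermediate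
12 | 2,5-bis(4-hydroxybenzoyl)-3,4-bis(4-hydroxyphenyl)-1H-pyrrole | O=C(c1ccc(O)cc1)c1[nH]c(C(=O)c2ccc(O)cc2)c(-c2ccc(O)cc2)c1-c1ccc(O)cc1 | intermediate
13 | 2,5-bis(3,5-dibromo-4-hydroxybenzoyl)-3,4-bis(3,5-dibromo-4-hydroxyphenyl)-1H-pyrrole | O=C(c1cc(Br)c(O)c(Br)c1)c1[nH]c(C(=O)c2cc(Br)c(O)c(Br)c2)c(-c2cc(Br)c(O)c(Br)c2)c1-c1cc(Br)c(O)c(Br)c1 | target

**Step count**

Total: 6 steps. Longest linear sequence: 6 steps, from 1 to 13.

**Steps most likely to fail**

Step 4. The second aroylation may stall once the first aroyl group has deactivated the pyrrole, and the acylium ion may then be diverted to the anisyl rings or to nitrogen. The fallback forms both carbon nucleophiles before either carbonyl is present. Setting out from 7, di-tert-butyl dicarbonate with catalytic 4-(dimethylamino)pyridine in MeCN would give tert-butyl 3,4-bis(4-methoxyphenyl)-1H-pyrrole-1-carboxylate F1. The carbamate directs twofold α-deprotonation by lithium 2,2,6,6-tetramethylpiperidide in THF at −78 °C to tert-butyl 2,5-dilithio-3,4-bis(4-methoxyphenyl)-1H-pyrrole-1-carboxylate F2. This is trapped in the same flask with commercial N,4-dimethoxy-N-methylbenzamide (Weinreb ketone synthesis, aqueous NH4Cl quench) to give tert-butyl 2,5-bis(4-methoxybenzoyl)-3,4-bis(4-methoxyphenyl)-1H-pyrrole-1-carboxylate F3. CF3CO2H in CH2Cl2 then removes the carbamate and the route is rejoined at 10.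

Step 6. Bromination may run unevenly: the two ketone-bearing phenol rings react more slowly than the two on C3 and C4, so partly brominated material may persist or precipitate while surplus bromine starts ipso attack or oxidation at the electron-rich rings. The fallback brings in the four bromines of the slow rings with the acylating agent and leaves only the fast rings for the end. Setting out from 7, commercial 3,5-dibromo-4-methoxybenzoic acid and SOCl2 would give 3,5-dibromo-4-methoxybenzoyl chloride F4. Under the AlCl3 conditions of step 4 this acylates 7 at C2 and C5 to give 2,5-bis(3,5-dibromo-4-methoxybenzoyl)-3,4-bis(4-methoxyphenyl)-1H-pyrrole F5; aryl bromides are inert to AlCl3 and BBr3. BBr3 then cleaves the four methyl ethers by way of 2,5-bis[3,5-dibromo-4-(dibromoboryloxy)benzoyl]-3,4-bis[4-(dibromoboryloxy)phenyl]-1H-pyrrole F6, hydrolysed on work-up to 2,5-bis(3,5-dibromo-4-hydroxybenzoyl)-3,4-bis(4-hydroxyphenyl)-1H-pyrrole F7. About four equivalents of Br2 in NaOAc-buffered AcOH then brominate the two reactive phenols, which rejoins the route at 13.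

Step 2. The second oxidative addition, next to the newly installed aryl group on an electron-rich N-silylpyrrole, may be slow enough for protodebromination or base-induced loss of the silyl group to compete. The fallback makes the halide partner electron-poor before coupling. Setting out from 3, Bu4NF in THF would give 3,4-dibromo-1H-pyrrole F8, used at once with NaH and benzenesulfonyl chloride to give 3,4-dibromo-1-(phenylsulfonyl)-1H-pyrrole F9. Coupling with 4 (Pd(PPh3)4, aqueous Na2CO3, 1,2-dimethoxyethane, reflux) should then give 3,4-bis(4-methoxyphenyl)-1-(phenylsulfonyl)-1H-pyrrole F10. NaOH in MeOH/THF at reflux removes the sulfonyl group and the route is rejoined at 7.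

**Further compounds**

F1 | step 4 | tert-butyl 3,4-bis(4-methoxyphenyl)-1H-pyrrole-1-carboxylate | COc1ccc(cc1)-c1cn(cc1-c1ccc(OC)cc1)C(=O)OC(C)(C)C
F2 | step 4 | tert-butyl 2,5-dilithio-3,4-bis(4-methoxyphenyl)-1H-pyrrole-1-carboxylate | [Li]c1n(C(=O)OC(C)(C)C)c([Li])c(-c2ccc(OC)cc2)c1-c1ccc(OC)cc1
F3 | step 4 | tert-butyl 2,5-bis(4-methoxybenzoyl)-3,4-bis(4-methoxyphenyl)-1H-pyrrole-1-carboxylate | COc1ccc(cc1)C(=O)c1n(C(=O)OC(C)(C)C)c(C(=O)c2ccc(OC)cc2)c(-c2ccc(OC)cc2)c1-c1ccc(OC)cc1
F4 | step 6 | 3,5-dibromo-4-methoxybenzoyl chloride | COc1c(Br)cc(cc1Br)C(Cl)=O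
F5 | step 6 | 2,5-bis(3,5-dibromo-4-methoxybenzoyl)-3,4-bis(4-methoxyphenyl)-1H-pyrrole | COc1ccc(cc1)-c1c(-c2ccc(OC)cc2)c(C(=O)c2cc(Br)c(OC)c(Br)c2)[nH]c1C(=O)c1cc(Br)c(OC)c(Br)c1
F6 | step 6 | 2,5-bis[3,5-dibromo-4-(dibromoboryloxy)benzoyl]-3,4-bis[4-(dibromoboryloxy)phenyl]-1H-pyrrole | O=C(c1cc(Br)c(OB(Br)Br)c(Br)c1)c1[nH]c(C(=O)c2cc(Br)c(OB(Br)Br)c(Br)c2)c(-c2ccc(OB(Br)Br)cc2)c1-c1ccc(OB(Br)Br)cc1
F7 | step 6 | 2,5-bis(3,5-dibromo-4-hydroxybenzoyl)-3,4-bis(4-hydroxyphenyl)-1H-pyrrole | O=C(c1cc(Br)c(O)c(Br)c1)c1[nH]c(C(=O)c2cc(Br)c(O)c(Br)c2)c(-c2ccc(O)cc2)c1-c1ccc(O)cc1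
F8 | step 2 | 3,4-dibromo-1H-pyrrole | Brc1c[nH]cc1Br
F9 | step 2 | 3,4-dibromo-1-(phenylsulfonyl)-1H-pyrrole | O=S(=O)(c1ccccc1)n1cc(Br)c(Br)c1
F10 | step 2 | 3,4-bis(4-methoxyphenyl)-1-(phenylsulfonyl)-1H-pyrrole | COc1ccc(cc1)-c1cn(cc1-c1ccc(OC)cc1)S(=O)(=O)c1ccccc1
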